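Wednesday's run is the simulated run nearest the flask in free catalyst: the substrate and reagent charges and the 40 min reagent feed are the same, but the flask holds 100 µM of free catalyst, less than Wednesday's 140 µM, a ratio of 0.714.

| flask | left-handed substrate | right-handed substrate | reagent | free catalyst | remark | time |
|---|---|---|---|---|---|---|
| Wednesday's | 0.010 M | 0.010 M | 0.030 M (fed, over 40 min) | 140 µM | run made earlier |  |
| Thursday's | 0.010 M | 0.010 M | 0.030 M (fed, over 40 min) | 220 µM | run made earlier |  |
| flask | 0.010 M | 0.010 M | 0.0300 M (fed, over 40 min) | 100 µM |  | 30 h |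

| run | time / h | left-handed product / % | right-handed product / % | left-handed substrate / % |
|---|---|---|---|---|
| Wednesday's | 2.50 | 4.9 | 16.0 | 43.9 |
| Wednesday's | 5.00 | 10.2 | 27.3 | 39.1 |
| Wednesday's | 8.00 | 17.0 | 35.7 | 33.4 |
| Wednesday's | 10.0 | 17.6 | 37.9 | 29.7 |
| Wednesday's | 12.0 | 22.3 | 41.6 | 29.4 |
| Wednesday's | 15.0 | 22.5 | 41.5 | 25.7 |
| Wednesday's | 20.0 | 23.4 | 45.7 | 25.3 |
| Thursday's | 2.50 | 8.7 | 22.7 | 40.8 |
| Thursday's | 5.00 | 17.4 | 36.3 | 33.7 |
| Thursday's | 8.00 | 23.6 | 43.2 | 24.8 |
| Thursday's | 10.0 | 25.6 | 45.0 | 23.8 |
| Thursday's | 12.0 | 28.9 | 49.4 | 20.8 |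
| Thursday's | 15.0 | 32.6 | 49.3 | 19.3 |
| Thursday's | 20.0 | 33.2 | 48.1 | 17.5 |

(standard deviation of a reading: 1 percentage point)

- excess of left-handed product over right-handed product in the product at 40 min
- excess of left-handed product over right-handed product in the product at 30 h
- part of the left-handed substrate and right-handed substrate charged together that has reacted at 30 h

- free catalyst is single-handed; left-handed substrate and right-handed substrate are mirror images of each other, charged as a racemate, each of them at the stated concentration
- an excess is below zero if the other one leads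

The reagent charge of 0.0300 M exceeds the 0.0200 M of both substrates together, yet the readings flatten. Call the reach the natural logarithm of charged over present [left-handed substrate]. If that substrate is lost in proportion to itself and to the catalyst still in its round, and that catalyst dies at a steady fractional rate, the rate integrates in closed form: reach equals catalyst charged times a time factor that levels off exponentially.

At 20.0 h the reach reads 0.681 on Wednesday and 1.05 on Thursday, a ratio of 1.54 for 1.57 times the catalyst. At 20.0 h the flask should therefore reach 0.714 of Wednesday's figure. Pooled, going from 10.0 h to 20.0 h multiplies the reach by 1.37, so each such interval adds 0.370 of the gain of the one before, and 30 h stands at 1.10 times the reach at 20.0 h.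

This gives the reach per catalyst charged at 30 h, 0.00529 µM⁻¹. The flask's reach is then 0.529. Wednesday's 20.0 h readings give a selectivity factor of 3.21, right-handed over left-handed. My reckoning for the flask leaves 29.5% left-handed and 9.13% right-handed substrate, so 61.4% has reacted, with excesses of −52.5% early and −33.2% at 30 h.

The forecast, a separate reckoning, says −52%, −34% and 60%: “This points to time-based catalyst death”.

The flask gives −51.3%, −31.2% and 64.3%.

    reagent → decomposition product (k = 1.50 × 10⁻⁷ s⁻¹)
    free catalyst → spent catalyst B (k = 2.50 × 10⁻⁵ s⁻¹)
    reagent + catalyst intermediate A → free catalyst + left-handed product (k = 0.390 M⁻¹ s⁻¹)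
    reagent + free catalyst → spent catalyst A (k = 0.00180 M⁻¹ s⁻¹)
    free catalyst + left-handed substrate ⇌ catalyst intermediate A (K = 54.0 M⁻¹, k = 4.00 M⁻¹ s⁻¹)
    free catalyst + right-handed substrate ⇌ catalyst intermediate B (K = 420 M⁻¹, k = 31.0 M⁻¹ s⁻¹)
    reagent + catalyst intermediate B → free catalyst + right-handed product (k = 0.150 M⁻¹ s⁻¹)

The flask ends with 27.9% left-handed and 7.84% right-handed substrate, a reach of 0.583 against the reckoned 0.529, and spent catalyst A and B together hold 92.2% of its catalyst. The neighbouring flask with 2.5 × 10⁻⁴ M of free catalyst has a reckoned reach of 1.32, which leaves 13.3% left-handed and 0.713% right-handed substrate. That neighbour's simulated run ends with 12.2% and 0.646%, an excess of −13.3%, and 87.1% reacted.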